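**Retrosynthetic overview**
1. Last C–C bond: C3–C4 of the (2Z,4E)-pentadienyl linker, made by Hiyama coupling of (Z)-vinylsilane 24 (rings B and C) with (E)-vinyl iodide 7 (ring A, fragment A). The Z-alkene comes from trans-hydrosilylation of a propynyl carbinol, and CH2OH comes from an ester.
2. Enabling feature: in the 7-oxabicyclo[4.1.0]hept-3-ene-2,5-diol core, the oxirane (C1, C6, O7; ring C) lies anti to a cis-diol at C2 and C5 that flanks the C3=C4 alkene of the carbocycle (ring B). This pattern is the reduced anti-1,4-endoperoxide of an arene oxide, and an arene oxide is the valence tautomer of a flat oxepine.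
3. Ring B, ring C, both ring carbinol C–O bonds and four stereocentres therefore arise at once from oxepine 18 (one stereocentre) and O2, by ring contraction from seven to six members.
4. The oxepine is built from a furan. Diels–Alder reaction with methyl 3-nitroacrylate and loss of HNO2 gives 7-oxanorbornadiene 15, a photochemical [2+2] gives the strained 3-oxaquadricyclane 16, and thermal opening gives 17. Overall, two carbons are inserted into the furan C3–C4 bond.
5. Ring order: ring A (step 2, epoxy-ene cyclisation); furan (bought) → oxanorbornadiene (step 10) → oxaquadricyclane (step 11) → oxepine (step 12) → rings B and C together (step 14).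

Key step: step 14

Assumption: 13, (R)-Alpine-Borane, the Shi ketone and BnMe2SiH are bought; 14–16 are carried as mixtures of ring diastereomers (only the carbinol centre is drawn), because all their ring stereocentres vanish in the flat oxepine 17.

**Fragment A (ring A)**

Step 1
Reactants: 1 geranyl acetate
Product: 2 (2E)-5-[(2R)-3,3-dimethyloxiran-2-yl]-3-methylpent-2-en-1-yl acetate
Conditions: 1,2:4,5-di-O-isopropylidene-β-D-erythro-hexo-2,3-diulo-2,6-pyranose (Shi ketone, cat.), Oxone (2KHSO5·KHSO4·K2SO4), K2CO3, Bu4NHSO4, MeCN–CH2(OMe)2/aq. borate buffer, 0 °C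
Reagents that add atoms: potassium peroxymonosulfate, OOS(=O)(=O)[O-].[K+]
Why: Shi epoxidation: the chiral dioxirane attacks the electron-richer 6,7-alkene (the 2,3-alkene is deactivated by the allylic acetate) through the spiro transition state that gives the (R)-epoxide.

Step 2
Reactants: 2 (R)-epoxygeranyl acetate
Product: 3 [(1S,5R)-5-hydroxy-2,6,6-trimethylcyclohex-2-en-1-yl]methyl acetate
Conditions: ZrCl4, CH2Cl2, −20 °C
Reagents that add atoms: none
Why: Biomimetic Lewis acid-promoted epoxy-ene (cationic polyene-type) cyclisation: anti attack of the (E)-alkene on the tertiary epoxide carbon in a chair-like array keeps the C–O centre, sets hydroxyl and acetoxymethyl cis-diequatorial (new centre S) and ends with loss of a ring proton to the endocyclic trisubstituted alkene.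

Step 3
Reactants: 3 hydroxy acetate
Product: 4 [(1S,5R)-2,6,6-trimethyl-5-(triethylsilyloxy)cyclohex-2-en-1-yl]methyl acetate
Conditions: Et3SiCl, imidazole, CH2Cl2, 0 → 23 °C
Reagents that add atoms: chlorotriethylsilane, CC[Si](Cl)(CC)CC
Why: Imidazole-assisted silyl ether formation masks the secondary alcohol, which would otherwise close a lactol onto the cis-disposed aldehyde of 6; no stereocentre is touched.

Step 4
Reactants: 4 silyl ether acetate
Product: 5 [(1S,5R)-2,6,6-trimethyl-5-(triethylsilyloxy)cyclohex-2-en-1-yl]methanol
Conditions: K2CO3 (cat.), MeOH, 0 °C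
Reagents that add atoms: none
Why: Base-catalysed transesterification (Zemplén-type methanolysis) removes the primary acetate while the hindered secondary silyl ether stays on.

Step 5
Reactants: 5 primary alcohol
Product: 6 (1S,5R)-2,6,6-trimethyl-5-(triethylsilyloxy)cyclohex-2-ene-1-carbaldehyde
Conditions: Dess–Martin periodinane, NaHCO3, CH2Cl2, 0 °C
Reagents that add atoms: none
Why: Dess–Martin oxidation under bicarbonate buffer stops at the aldehyde without epimerising the α-centre or moving the β,γ-double bond into conjugation.

Step 6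
Reactants: 6 aldehyde
Product: 7 {[(1R,5S)-5-[(E)-2-iodoethenyl]-4,6,6-trimethylcyclohex-3-en-1-yl]oxy}triethylsilane (fragment A; same spatial arrangement as in 6)
Conditions: CrCl2, CHI3, THF, 0 °C
Reagents that add atoms: iodoform, IC(I)I
Why: Takai olefination: the geminal dichromium species from CHI3 adds to the hindered aldehyde under non-basic conditions and anti-elimination gives the (E)-vinyl iodide with the α-centre intact.

**Rings B and C**

Step 7
Reactants: 8 furan-2-carbonyl chloride; 9 propyne
Product: 10 1-(furan-2-yl)but-2-yn-1-one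
Conditions: PdCl2(PPh3)2 (cat.), CuI (cat.), Et3N, THF, 23 °C
Reagents that add atoms: none
Why: Acyl Sonogashira coupling of an acid chloride with a terminal alkyne gives the ynone directly, and the furan is inert to the catalyst pair.

Step 8
Reactants: 10 ynone
Product: 11 (1S)-1-(furan-2-yl)but-2-yn-1-ol
Conditions: (R)-Alpine-Borane (B-isopinocampheyl-9-BBN from (+)-α-pinene), neat, 23 °C; then HOCH2CH2NH2, Et2O, 0 °C
Reagents that add atoms: none
Why: Midland reduction: in the boat-like six-membered hydride transfer the slim alkynyl group sits next to the pinane methyl group and the furyl group in the open position, which for the reagent from (+)-α-pinene gives the (S)-carbinol.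

Step 9
Reactants: 11 (S)-carbinol
Product: 12 {[(1S)-1-(furan-2-yl)but-2-yn-1-yl]oxy}triethylsilane
Conditions: Et3SiCl, imidazole, CH2Cl2, 0 °C
Reagents that add atoms: chlorotriethylsilane, CC[Si](Cl)(CC)CC
Why: Silyl ether formation; the free hydroxyl must be masked because it could add across the carbonyl ylide that is passed in step 12.

Step 10
Reactants: 12 furan silyl ether; 13 methyl (E)-3-nitroacrylate
Product: 15 methyl 4-[(1S)-1-(triethylsilyloxy)but-2-yn-1-yl]-7-oxabicyclo[2.2.1]hepta-2,5-diene-2-carboxylate, via nitro cycloadduct 14 (not isolated)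
Conditions: CH2Cl2 (concentrated), 23 °C, dark; then DBU, 0 °C
Reagents that add atoms: none
Why: Diels–Alder reaction followed by E1cB loss of nitrous acid: the nitro group, the stronger acceptor, rules the polar asynchronous transition state, so the nucleophilic free C5 of the 2-alkylfuran bonds to the ester-bearing carbon and the nitro-bearing carbon ends next to the substituted bridgehead, after which DBU removes the ester α-proton and nitrite, making 13 a propiolate equivalent of reversed regiochemistry (the new ring stereocentres are of no consequence).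

Step 11
Reactants: 15 7-oxanorbornadiene
Product: 16 methyl 4-[(1S)-1-(triethylsilyloxy)but-2-yn-1-yl]-3-oxatetracyclo[3.2.0.0^2,7.0^4,6]heptane-1-carboxylate
Conditions: hν (254 nm), Et2O, −20 °C
Reagents that add atoms: none
Why: Intramolecular [2+2] photocycloaddition of the norbornadiene-to-quadricyclane type, known for acceptor-substituted 7-oxanorbornadienes: excitation of the enoate joins the two facing double bonds and stores the strain that drives step 12.

Step 12
Reactants: 16 3-oxaquadricyclane
Product: 17 methyl 7-[(1S)-1-(triethylsilyloxy)but-2-yn-1-yl]oxepine-4-carboxylate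
Conditions: toluene (dilute, base-washed glass), 110 °C
Reagents that add atoms: none
Why: Thermal [σ2+σ2] cycloreversion of an acceptor-substituted 3-oxaquadricyclane: the cyclopropane bonds between the oxygen-bearing carbons and the former enoate carbons break (donor–acceptor activation) to a cyclobutene-fused carbonyl ylide whose ring opening gives the oxepine with the ester at C4 and the side chain at C7, three perimeter bonds of the carbocycle of 15 having been cut so that the six carbons now lie in a seven-membered ring with oxygen.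

Step 13
Reactants: 17 oxepine silyl ether
Product: 18 methyl 7-[(1S)-1-hydroxybut-2-yn-1-yl]oxepine-4-carboxylate
Conditions: Bu4NF, AcOH (1:1), THF, 0 °C
Reagents that add atoms: none
Why: Fluoride desilylation buffered with acetic acid frees the carbinol without building up an alkoxide (fragmentation to a phenol) or free acid (aromatisation of the arene oxide tautomer).

Step 14
Reactants: 18 oxepine carbinol
Product: 21 methyl (1S,2R,5S,6S)-2,5-dihydroxy-6-[(1S)-1-hydroxybut-2-yn-1-yl]-7-oxabicyclo[4.1.0]hept-3-ene-3-carboxylate, via arene oxide 19 (not isolated), via endoperoxide 20 (not isolated)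
Conditions: O2, 5,10,15,20-tetraphenylporphyrin (cat.), hν (visible), CH2Cl2, −40 °C; then thiourea, MeOH, −40 → 0 °C
Reagents that add atoms: dioxygen, O=O
Why: Oxepine 18 equilibrates rapidly with its arene oxide valence tautomers by a thermally allowed disrotatory 6π electrocyclisation that bonds C2 to C7; this single C–C bond contracts the seven-membered ring to the six-membered carbocycle (ring B) and closes the oxirane (ring C) at the same time, singlet oxygen then traps the planar cyclohexadiene of 19 in a suprafacial [4+2] cycloaddition (closure of the transient 1,2-dioxane bridge of 20), and thiourea cleaves only the O–O bond. The closest known reaction type is the dye-sensitised photooxygenation of oxepine/benzene oxide systems, including congeners that carry an oxygenated carbon on the oxirane, followed by thiourea reduction to anti-epoxy-cyclohexene-cis-1,4-diols. The cis fusion of the two oxirane carbons follows from the disrotatory closure, the cis relation of the two new carbinol carbons from the suprafacial addition, and their anti relation to the oxirane from approach of oxygen to the face away from the epoxide oxygen. The absolute sense is relayed from the (S)-carbinol: with its hydrogen in the narrow sector between the oxirane oxygen and the oxirane CH, arene oxide 19 holds the hydroxyl under the reacting face next to the diene terminus, where it hydrogen-bonds to the incoming oxygen (the hydroxy-group directivity known for singlet oxygen and chiral allylic or benzylic alcohols), and turns the propynyl arm outward, whereas the other diastereomer would turn the propynyl arm into that face and the hydroxyl away from it. Both arene oxides interconvert through 18 far faster than either is trapped, so all material can drain through the faster channel (Curtin–Hammett situation). The step needs chemoselectivity for the diene over the enol ether bonds of 18 and over the side chain, which is secured by the push–pull deactivation of the oxepine triene by the ester, by the inertness of the alkyne to singlet oxygen and by bringing in the oxidisable diene and ring A only afterwards, while the non-polar solvent and low temperature keep the hydrogen bond and stop 20 from rearranging to a bis-epoxide.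

Step 15
Reactants: 21 alkynyl triol
Product: 22 methyl (1S,2R,5S,6S)-6-[(1S,2Z)-3-(benzyldimethylsilyl)-1-hydroxybut-2-en-1-yl]-2,5-dihydroxy-7-oxabicyclo[4.1.0]hept-3-ene-3-carboxylate
Conditions: BnMe2SiH, [Cp*Ru(MeCN)3]PF6 (cat.), acetone, 0 → 23 °C
Reagents that add atoms: benzyldimethylsilane, C[SiH](C)Cc1ccccc1
Why: Ruthenium-catalysed trans-hydrosilylation of a propargylic alcohol: hydrogen and silicon add to opposite faces with silicon on the distal, methyl-bearing carbon, which fixes the (Z)-trisubstituted alkene with silicon cis to the carbinol carbon and tolerates epoxide, enoate and free hydroxyls.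

Step 16
Reactants: 22 vinylsilane triol
Product: 23 methyl (1S,2R,5S,6S)-6-[(1S,2Z)-3-(benzyldimethylsilyl)-1-(triethylsilyloxy)but-2-en-1-yl]-2,5-bis(triethylsilyloxy)-7-oxabicyclo[4.1.0]hept-3-ene-3-carboxylate
Conditions: Et3SiOTf, 2,6-lutidine, CH2Cl2, −78 → 0 °C
Reagents that add atoms: triethylsilyl trifluoromethanesulfonate, CC[Si](CC)(CC)OS(=O)(=O)C(F)(F)F
Why: Silyl triflate/lutidine silylation caps all three secondary alcohols, so that no aluminium alkoxide next to the oxirane can direct hydride into it in step 17.

Step 17
Reactants: 23 tris(silyl ether) ester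
Product: 24 [(1S,2R,5S,6S)-6-[(1S,2Z)-3-(benzyldimethylsilyl)-1-(triethylsilyloxy)but-2-en-1-yl]-2,5-bis(triethylsilyloxy)-7-oxabicyclo[4.1.0]hept-3-en-3-yl]methanol
Conditions: i-Bu2AlH, CH2Cl2, −78 °C; aq. potassium sodium tartrate
Reagents that add atoms: none
Why: 1,2-Reduction of the enoate with i-Bu2AlH at low temperature gives the allylic alcohol and leaves oxirane, silyl ethers and vinylsilane untouched.

Step 18
Reactants: 24 vinylsilane; 7 vinyl iodide (fragment A)
Product: 27 (1R,2S,5R,6S)-4-(hydroxymethyl)-1-{(1S,2Z,4E)-1-hydroxy-5-[(1S,5R)-5-hydroxy-2,6,6-trimethylcyclohex-2-en-1-yl]-3-methylpenta-2,4-dien-1-yl}-7-oxabicyclo[4.1.0]hept-3-ene-2,5-diol (CNP0389279.1), via silanol 25 (not isolated), via hydroxy iodide 26 (not isolated)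
Conditions: Bu4NF (excess), THF, 0 → 23 °C; then 7, Pd2(dba)3·CHCl3 (cat.), 23 °C
Reagents that add atoms: none
Why: Hiyama coupling with fluoride activation: Bu4NF cleaves the benzyl–silicon bond to the silanol and all four triethylsilyl ethers, and the palladium-catalysed cross-coupling of silanol and vinyl iodide proceeds with retention at both alkenes to give the (2Z,4E)-diene of the target.

**Compound list**
1 | geranyl acetate | CC(C)=CCC/C(C)=C/COC(C)=O | starting material
2 | (2E)-5-[(2R)-3,3-dimethyloxiran-2-yl]-3-methylpent-2-en-1-yl acetate | CC(=O)OC/C=C(C)/CC[C@H]1OC1(C)C | intermediate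
3 | [(1S,5R)-5-hydroxy-2,6,6-trimethylcyclohex-2-en-1-yl]methyl acetate | CC1=CC[C@@H](O)C(C)(C)[C@H]1COC(C)=O | intermediate
4 | triethylsilyl ether of 3 | CC1=CC[C@@H](O[Si](CC)(CC)CC)C(C)(C)[C@H]1COC(C)=O | intermediate
5 | [(1S,5R)-2,6,6-trimethyl-5-(triethylsilyloxy)cyclohex-2-en-1-yl]methanol | CC1=CC[C@@H](O[Si](CC)(CC)CC)C(C)(C)[C@H]1CO | intermediate
6 | (1S,5R)-2,6,6-trimethyl-5-(triethylsilyloxy)cyclohex-2-ene-1-carbaldehyde | CC1=CC[C@@H](O[Si](CC)(CC)CC)C(C)(C)[C@H]1C=O | intermediate
7 | (E)-vinyl iodide, fragment A | CC1=CC[C@@H](O[Si](CC)(CC)CC)C(C)(C)[C@H]1/C=C/I | intermediate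
8 | furan-2-carbonyl chloride | O=C(Cl)c1ccco1 | starting material
9 | propyne | CC#C | starting material
10 | 1-(furan-2-yl)but-2-yn-1-one | CC#CC(=O)c1ccco1 | intermediate
11 | (1S)-1-(furan-2-yl)but-2-yn-1-ol | CC#C[C@H](O)c1ccco1 | intermediate
12 | triethylsilyl ether of 11 | CC#C[C@H](O[Si](CC)(CC)CC)c1ccco1 | intermediate
13 | methyl (E)-3-nitroacrylate | COC(=O)/C=C/[N+](=O)[O-] | starting material
14 | methyl 3-nitro-4-[(1S)-1-(triethylsilyloxy)but-2-yn-1-yl]-7-oxabicyclo[2.2.1]hept-5-ene-2-carboxylate (nitro and ester trans, ring diastereomers) | CC#C[C@H](O[Si](CC)(CC)CC)C12C=CC(O1)C(C(=O)OC)C2[N+](=O)[O-] | intermediate (not isolated)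
15 | methyl 4-[(1S)-1-(triethylsilyloxy)but-2-yn-1-yl]-7-oxabicyclo[2.2.1]hepta-2,5-diene-2-carboxylate | CC#C[C@H](O[Si](CC)(CC)CC)C12C=CC(O1)C(C(=O)OC)=C2 | intermediate
16 | methyl 4-[(1S)-1-(triethylsilyloxy)but-2-yn-1-yl]-3-oxatetracyclo[3.2.0.0^2,7.0^4,6]heptane-1-carboxylate | CC#C[C@H](O[Si](CC)(CC)CC)C12OC3C4C1C2C34C(=O)OC | intermediate
17 | methyl 7-[(1S)-1-(triethylsilyloxy)but-2-yn-1-yl]oxepine-4-carboxylate | CC#C[C@H](O[Si](CC)(CC)CC)C1=CC=C(C(=O)OC)C=CO1 | intermediate
18 | methyl 7-[(1S)-1-hydroxybut-2-yn-1-yl]oxepine-4-carboxylate | CC#C[C@H](O)C1=CC=C(C(=O)OC)C=CO1 | intermediate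
19 | methyl (1S,6S)-6-[(1S)-1-hydroxybut-2-yn-1-yl]-7-oxabicyclo[4.1.0]hepta-2,4-diene-3-carboxylate (arene oxide) | CC#C[C@H](O)[C@]12O[C@H]1C=C(C(=O)OC)C=C2 | intermediate (not isolated)
20 | methyl 4-[(1S)-1-hydroxybut-2-yn-1-yl]-3,6,7-trioxatricyclo[3.2.2.0^2,4]non-8-ene-8-carboxylate, peroxide bridge anti to the oxirane oxygen | CC#C[C@H](O)[C@]12O[C@H]1[C@@H]3OO[C@H]2C=C3C(=O)OC | intermediate (not isolated)
21 | methyl (1S,2R,5S,6S)-2,5-dihydroxy-6-[(1S)-1-hydroxybut-2-yn-1-yl]-7-oxabicyclo[4.1.0]hept-3-ene-3-carboxylate | CC#C[C@H](O)[C@]12O[C@H]1[C@H](O)C(C(=O)OC)=C[C@@H]2O | intermediate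
22 | (Z)-benzyldimethylvinylsilane triol ester | C[Si](C)(Cc1ccccc1)/C(C)=C\[C@H](O)[C@]12O[C@H]1[C@H](O)C(C(=O)OC)=C[C@@H]2O | intermediate
23 | tris(triethylsilyl) ether of 22 | C[Si](C)(Cc1ccccc1)/C(C)=C\[C@H](O[Si](CC)(CC)CC)[C@]12O[C@H]1[C@H](O[Si](CC)(CC)CC)C(C(=O)OC)=C[C@@H]2O[Si](CC)(CC)CC | intermediate
24 | allylic alcohol from 23 | C[Si](C)(Cc1ccccc1)/C(C)=C\[C@H](O[Si](CC)(CC)CC)[C@]12O[C@H]1[C@H](O[Si](CC)(CC)CC)C(CO)=C[C@@H]2O[Si](CC)(CC)CC | intermediate
25 | (Z)-vinyl(dimethyl)silanol of the desilylated core (tetraol) | C[Si](C)(O)/C(C)=C\[C@H](O)[C@]12O[C@H]1[C@H](O)C(CO)=C[C@@H]2O | intermediate (not isolated)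
26 | (1R,5S)-5-[(E)-2-iodoethenyl]-4,6,6-trimethylcyclohex-3-en-1-ol | CC1=CC[C@@H](O)C(C)(C)[C@H]1/C=C/I | intermediate (not isolated)
27 | CNP0389279.1 | CC1=CC[C@@H](O)C(C)(C)[C@H]1/C=C/C(C)=C\[C@H](O)[C@]12O[C@H]1[C@H](O)C(CO)=C[C@@H]2O | target

**Step count and risks**
Total step count: 18. Longest linear sequence: 12 (steps 7–18, from furan-2-carbonyl chloride).

Steps most likely to fail:

**Step 14.** Process at risk: slow trapping of the ester-deactivated diene. Facial discrimination between the two equilibrating arene oxides would then erode, and oxidation of the enol ether bonds of the oxepine tautomer could compete. The fallback uses another oxidation level and another order of events, and it sets out from 17.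
- The ester is reduced first (i-Bu2AlH, toluene, −78 °C) to the silyl-protected oxepinylmethanol F1.
- Buffered fluoride frees the carbinol to give the oxepine diol F2.
- Photooxygenation at −78 °C then runs through the electron-richer arene oxide F3 and its anti-endoperoxide F4.
- Thiourea gives the alkynyl tetraol F5, and trans-hydrosilylation as in step 15 gives the vinylsilane tetraol F6.
- Bu4NF turns F6 into silanol 25, where the route is rejoined inside step 18. Steps 16 and 17 fall away.

**Step 10.** Process at risk: erosion of regiocontrol next to the bulky bridgehead substituent, and cycloreversion of the adduct before nitrous acid is lost. The fallback enforces regiochemistry with a temporary tether instead of by electronics, and it sets out from 11.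
- The carbinol is silylated with methyl 3-(chlorodimethylsilyl)propiolate (made in the flask from methyl propiolate, LiN(SiMe3)2 and Me2SiCl2) to the silicon-tethered furan ynoate F7.
- The intramolecular Diels–Alder reaction (toluene, 80 °C) can only join the silicon-bearing alkyne carbon to the substituted furan carbon, and it gives the oxasilolane-fused oxanorbornadiene F8.
- Bu4NF cleaves the Si–O bond and protodesilylates the vinylsilane to the hydroxy oxanorbornadiene F9.
- Et3SiCl/imidazole comes back to the route at 15.

**Step 18.** Process at risk: protodesilylation of the hindered vinylsilane, and base-induced epoxide migration (Payne type) of the freed epoxy alcohols under excess fluoride. The fallback reverses the polarity of the coupling, avoids fluoride in the C–C bond formation, and sets out from 24 and 6.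
- Iododesilylation of 24 with retention (N-iodosuccinimide, 2,6-lutidine, (CF3)2CHOH, 0 °C) gives the (Z)-vinyl iodide F10.
- Aldehyde 6 is homologated with Cl2CHBpin, CrCl2 and LiI (boron variant of the Takai olefination) to the (E)-vinylboronate F11.
- Suzuki coupling (Pd(PPh3)4, aq. K3PO4, THF) gives the tetrakis(triethylsilyl) ether F12.
- Et3N·3HF in MeCN removes the silyl groups under near-neutral conditions and comes back to the route at 27.

**Further compounds**
F1 | step 14 | {7-[(1S)-1-(triethylsilyloxy)but-2-yn-1-yl]oxepin-4-yl}methanol | CC#C[C@H](O[Si](CC)(CC)CC)C1=CC=C(CO)C=CO1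
F2 | step 14 | (1S)-1-[5-(hydroxymethyl)oxepin-2-yl]but-2-yn-1-ol | CC#C[C@H](O)C1=CC=C(CO)C=CO1
F3 | step 14 | arene oxide tautomer of F2 | CC#C[C@H](O)[C@]12O[C@H]1C=C(CO)C=C2
F4 | step 14 | anti-1,4-endoperoxide of F3 | CC#C[C@H](O)[C@]12O[C@H]1[C@@H]3OO[C@H]2C=C3CO
F5 | step 14 | alkynyl tetraol (hydroxymethyl analogue of 21) | CC#C[C@H](O)[C@]12O[C@H]1[C@H](O)C(CO)=C[C@@H]2O
F6 | step 14 | (Z)-benzyldimethylvinylsilane tetraol | C[Si](C)(Cc1ccccc1)/C(C)=C\[C@H](O)[C@]12O[C@H]1[C@H](O)C(CO)=C[C@@H]2O
F7 | step 10 | methyl 3-({[(1S)-1-(furan-2-yl)but-2-yn-1-yl]oxy}dimethylsilyl)prop-2-ynoate | CC#C[C@H](O[Si](C)(C)C#CC(=O)OC)c1ccco1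
F8 | step 10 | oxasilolane-fused 7-oxanorbornadiene ester | CC#C[C@@H]1O[Si](C)(C)C2=C(C(=O)OC)C3C=CC12O3
F9 | step 10 | methyl 4-[(1S)-1-hydroxybut-2-yn-1-yl]-7-oxabicyclo[2.2.1]hepta-2,5-diene-2-carboxylate | CC#C[C@H](O)C12C=CC(O1)C(C(=O)OC)=C2
F10 | step 18 | (Z)-vinyl iodide of the tris(triethylsilyl)-protected core | I/C(C)=C\[C@H](O[Si](CC)(CC)CC)[C@]12O[C@H]1[C@H](O[Si](CC)(CC)CC)C(CO)=C[C@@H]2O[Si](CC)(CC)CC
F11 | step 18 | (E)-vinylboronic acid pinacol ester of ring A | CC1=CC[C@@H](O[Si](CC)(CC)CC)C(C)(C)[C@H]1/C=C/B1OC(C)(C)C(C)(C)O1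
F12 | step 18 | tetrakis(triethylsilyl) ether of 27 | CC1=CC[C@@H](O[Si](CC)(CC)CC)C(C)(C)[C@H]1/C=C/C(C)=C\[C@H](O[Si](CC)(CC)CC)[C@]12O[C@H]1[C@H](O[Si](CC)(CC)CC)C(CO)=C[C@@H]2O[Si](CC)(CC)CC
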